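Percentage points of the substrate charged are the unit of these readings, and a reading scatters by 0.3 percentage points.

| setting | amber | blue | green | beta | delta |
|---|---|---|---|---|---|
| substrate | 0.028 M | 0.028 M | 0.028 M | 0.028 M | 0.028 M |
| reagent | 0.015 M | 0.030 M | 0.0364 M | 0.0364 M | 0.0200 M |
| free catalyst | 2.8 mM | 2.8 mM | 7.3 mM | 2.8 mM | 12 mM |
| temperature | 105 °C | 116 °C | 105 °C | 110 °C | 110 °C |
| remark | run made earlier | run made earlier | run made earlier |  |  |
| time |  |  |  | 4.0 min | 4.0 min |

| run | time / min | target / % | isomer of the product / % | substrate / % |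
|---|---|---|---|---|
| amber | 0.333 | 24.6 | 0.1 | 65.7 |
| amber | 0.667 | 41.4 | 0 | 48.5 |
| amber | 1.50 | 52.4 | 0.6 | 36.9 |
| amber | 4.00 | 53.3 | 0.9 | 36.5 |
| blue | 0.500 | 83.8 | 2.7 | 4.5 |
| blue | 1.33 | 82.6 | 16.5 | 0.2 |
| blue | 2.50 | 83.1 | 16.6 | 0 |
| blue | 4.00 | 83.1 | 16.7 | 0 |
| green | 0.500 | 75.9 | 21.2 | 0 |
| green | 1.33 | 76.5 | 21.6 | 0 |
| green | 2.50 | 76.3 | 21.4 | 0 |
| green | 4.00 | 75.9 | 21.1 | 0 |

(scatter of a reading: 0.3 percentage points)

- the flask that ends with the higher share of target in all that became target or isomer of the product, or "neither" when 2 percentage points or less lies between them (beta / delta / neither)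
- share of target in all that became target or isomer of the product, beta
- share of target in all that became target or isomer of the product, delta

In the first instants, free catalyst takes up substrate in a bound form. At 4.00 min the amber run misses 9.30% of its substrate, close to its catalyst charge of 10.0% of the substrate. In the middle, reagent turns substrate into target one for one. Amber's target stops at 53.3%, and its reagent, the limiting reagent, covers 53.6%. Isomer stays small while substrate stands: amber ends with 0.9% isomer beside 36.5% substrate.

At the end, once blue and green read 0% substrate, target and isomer hold a steady ratio. Green keeps isomer over target at 0.280 at 105 °C, and blue keeps 0.200 at 116 °C. Taking the logarithm of that ratio as straight in temperature over this narrow span gives 0.241 at 110 °C. The plateau share, the fraction of target in target plus isomer once the two stand in balance (thermodynamic control), is then 80.6%.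

That plateau asks for free catalyst at the end, so the thing to watch is the catalyst charge minus the substrate excess over reagent. Beta has more reagent than substrate, by 8.40 mM, as blue did. Delta has a substrate excess of 8.00 mM against 12 mM of catalyst, which leaves 4.00 mM spare, more than blue's whole charge of 2.8 mM. This reckoning therefore puts both flasks at 80.6%, with no gap between them.

The forecast differs: it gave 91% (86% to 95%) for beta and 79% (71% to 87%) for delta, hence beta, holding that “the bound pool and last traces of substrate go to isomer”.

The flasks give 80.6% for beta and 80.6% for delta, so the answer is neither.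

    target + free catalyst ⇌ isomer of the product + free catalyst, rate k1*[free catalyst]*[target] forward; the back reaction follows from the equilibrium constant (K = 0.240, k = 25.2 L mol⁻¹ s⁻¹, Ea = 39.0 kJ mol⁻¹, ΔH = −37.0 kJ mol⁻¹)
    substrate + free catalyst → catalyst intermediate A (k = 1850 L mol⁻¹ s⁻¹, Ea = 56.0 kJ mol⁻¹)
    reagent + catalyst intermediate A → catalyst intermediate B (k = 26.9 L mol⁻¹ s⁻¹, Ea = 49.0 kJ mol⁻¹)
    catalyst intermediate B → by-product + catalyst intermediate C (k = 1.11 s⁻¹, Ea = 100 kJ mol⁻¹)
    catalyst intermediate C ⇌ free catalyst + target (K = 0.279 M, k = 0.826 s⁻¹, Ea = 85.0 kJ mol⁻¹, ΔH = 46.0 kJ mol⁻¹)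
    (constants at 110 °C)

In delta at 4.00 min, target and isomer relax by their own step with a half-life of 1.41 s, shorter than the 4.0 min of the run. Delta's pair stands at 80.6%, with 31.5% of the catalyst free, 1.80% as catalyst intermediate C and 8.00 mM held as catalyst intermediate A. A neighbour of delta, charged with 0.0048 M of catalyst, falls 3.20 mM short of the substrate excess over reagent. That neighbour ends with 0% free catalyst, 11% unbound substrate and a share of 98.3%, above the plateau share of 80.6%.

All runs are simulated on assumed constants, and the scatter is random.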